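The numbers in the tables stem from a simulated flask for an exercise; scatter was added.

The flask is read at 80 min, later than any reading so far, so the meeting first asked how far the earlier runs could be carried.

| flask | starting material | reagent | second substrate | remark | time |
|---|---|---|---|---|---|
| ash | 19 mM | 28.5 mM | 13 mM | run made earlier |  |
| birch | 19 mM | 28.5 mM | 28 mM | run made earlier |  |
| cedar | 38 mM | 28.5 mM | 19 mM | run made earlier |  |
| flask | 19 mM | 28.5 mM | 19.0 mM |  | 80 min |

| run | time / min | target / % | dormant form / % |
|---|---|---|---|
| ash | 3.00 | 4.3 | 24.3 |
| ash | 10.0 | 5.7 | 49.9 |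
| ash | 20.0 | 4.1 | 62.6 |
| ash | 30.0 | 3.1 | 65.7 |
| ash | 40.0 | 2.2 | 66.5 |
| ash | 50.0 | 2.5 | 66.4 |
| ash | 60.0 | 2.0 | 68.0 |
| birch | 3.00 | 2.6 | 23.7 |
| birch | 10.0 | 3.8 | 51.3 |
| birch | 20.0 | 3.2 | 62.5 |
| birch | 30.0 | 3.3 | 65.5 |
| birch | 40.0 | 2.7 | 66.5 |
| birch | 50.0 | 2.2 | 66.9 |
| birch | 60.0 | 2.4 | 67.7 |
| cedar | 6.00 | 3.8 | 39.3 |
| cedar | 15.0 | 3.3 | 59.7 |
| cedar | 30.0 | 2.9 | 65.4 |
| cedar | 50.0 | 2.2 | 66.9 |
| cedar | 60.0 | 3.2 | 67.3 |

(readings scatter by 0.5 percentage points)

- what was read earlier has a scatter of 0.5 percentage points, one standard deviation
- steps thought possible: starting material + reagent <-> target; second substrate + reagent <-> second product; starting material <-> dormant form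

1. the target in the flask at 80 min, as a percentage of the starting material charged
2. the dormant form in the flask at 80 min, as a percentage of the starting material charged
3. the starting material in the flask at 80 min, as a percentage of the starting material charged
4. concentration of reagent at 80 min, in mM

The chair noted that the dormant form last read 68.0%, 67.7% and 67.3% in the ash, birch and cedar runs, although cedar was charged with 38 mM of starting material against 19 mM. I proposed carrying one number, the dormant ratio: [dormant form] over [starting material] once both stop moving, the equilibrium constant of that step. Taking starting material as what target and dormant form leave, the last two readings of each run give 2.21.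

I then reckoned by rounds. With no target, the ratio leaves 31.1% as starting material. The same readings put target at 7.95% of the starting material, so target is 2.48%. Putting that back leaves 30.4% starting material and 67.2% dormant form, and once more gives target 2.42%. The ratio says nothing about [reagent], so I gave no figure for it.

The author of the forecast gave target 2.4%, dormant form 67.8%, starting material 29.8%, a little below mine, and [reagent] 13 mM, adding: “Reagent is poorly defined because it was never measured.”

The flask gives target 2.19%, dormant form 67.2%, starting material 30.6% and [reagent] 17.9 mM.

    starting material + reagent ⇌ target (K = 3.88 M⁻¹, k = 0.00786 M⁻¹ s⁻¹)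
    second substrate + reagent ⇌ second product (K = 262 M⁻¹, k = 0.00824 M⁻¹ s⁻¹)
    starting material ⇌ dormant form (K = 2.20, k = 0.00169 s⁻¹)

In this flask the ratio of 2.21 read from the runs stands beside 2.20 from the result. The forecast's percentages fall within their margins, but its [reagent] is low by a factor of 1.38. The neighbouring flask is charged with 32 mM of second substrate and holds target 1.63%. Putting that target through the same reckoning gives starting material 30.6% and dormant form 67.7%. The simulation of that flask gives 30.8% and 67.6%, with [reagent] at 12.9 mM.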